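Readings and results were generated by integration from invented constants; scatter was added.

Amounts first: the flask holds 10.0 mM of solid reagent against 20.0 mM of the two substrates together, and each molecule of product costs one partner, which comes out of the solid reagent. So the solid reagent is the limiting reagent, and the reacted part, c, has a ceiling of 50.0%. The protic impurity also consumes partner, and if this flask's 5.00 mM took its whole charge, c would stop at 25.0%.

| flask | left-handed substrate | right-handed substrate | protic impurity | solid reagent | free catalyst | remark | time |
|---|---|---|---|---|---|---|---|
| ochre | 10 mM | 10 mM | 10 mM | 10 mM | 20 µM | run made earlier |  |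
| flask | 10 mM | 10 mM | 5.00 mM | 10.0 mM | 20 µM |  | 5.0 h |

ochre run (percent of the left-handed substrate and right-handed substrate together charged)

| time / min | left-handed substrate / % | right-handed substrate / % |
|---|---|---|
| 8.00 | 49.0 | 49.3 |
| 12.0 | 50.0 | 49.8 |
| 20.0 | 47.9 | 48.3 |
| 30.0 | 46.5 | 47.7 |
| 50.0 | 43.4 | 46.5 |
| 90.0 | 36.0 | 42.4 |

(scatter of a reading: 0.5 percentage points)

1. part of the left-handed substrate and right-handed substrate charged together that has reacted at 5.0 h
2. excess of left-handed product over right-handed product in the product at 5.0 h
3. excess of right-handed substrate over left-handed substrate among what is left of the two at 5.0 h

- free catalyst is single-handed; left-handed substrate and right-handed substrate are mirror images of each other, charged as a racemate, each of them at the stated concentration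
- given per volume of solution although it is solid: solid reagent
- reactions considered so far: partner + catalyst intermediate A -> free catalyst + left-handed product; free catalyst + right-handed substrate <-> catalyst intermediate B; partner + catalyst intermediate B -> free catalyst + right-handed product; solid reagent <-> partner; partner + protic impurity -> quenched reagent; free catalyst + left-handed substrate <-> catalyst intermediate A
- at the start none of the solid reagent is in solution
- an excess is the difference of the two amounts in percent of their sum
- an excess is below zero if the other one leads
- no earlier run changes the charge of protic impurity; that part of a forecast is a guess

But a ceiling counts only if the flask reaches it in time. The ochre run has the same charges of solid reagent and catalyst, and between 50.0 min and 90.0 min it makes product at 0.0575 mM min⁻¹. I define the run-out time t_x as the solid reagent charged divided by that rate, the latest time for the solid to be gone if partner enters at least as fast as product appears, and so the crossing from control by feed to control by charge: 2.90 h. This is shorter than the 5.0 h allowed, so I expect the charge to govern.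

My first objection is that a product rate is not a dissolution rate, and that this one is read from a single late stretch of scattered readings. The reading between 20.0 min and 50.0 min gives a lower product rate, 0.0420 mM min⁻¹, but the same division with it gives 3.97 h, still shorter than the 5.0 h allowed. My second objection is harder: where between floor and ceiling does c lie? No earlier run varies the impurity, so I can only guess. The ochre run has 4.32 mM of product at 90.0 min with twice this impurity charge, so I commit to c nearer the ceiling than the floor.

The forecast gives 33%, 27% and 13.5% for c, eP and eS, holding “so the limit is stoichiometric”.

The flask gives c = 44.4%, eP = 23.9% and eS = 19.0%.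

    partner + catalyst intermediate A → free catalyst + left-handed product (k = 3600 M⁻¹ min⁻¹)
    free catalyst + right-handed substrate ⇌ catalyst intermediate B (K = 77.0 M⁻¹, k = 36000 M⁻¹ min⁻¹)
    partner + catalyst intermediate B → free catalyst + right-handed product (k = 1600 M⁻¹ min⁻¹)
    solid reagent ⇌ partner, rate k4*(cs4 - [partner]) while solid is left; crystals form when [partner] > cs4 (solubility = 4.40 mM, k = 0.0330 min⁻¹)
    partner + protic impurity → quenched reagent (k = 0.710 M⁻¹ min⁻¹)
    free catalyst + left-handed substrate ⇌ catalyst intermediate A (K = 67.0 M⁻¹, k = 24000 M⁻¹ min⁻¹)

Its solid reagent stands at 0% by 2.50 h, inside t_x, and 1.10 mM of quenched reagent stands at 5.00 h, with c 5.6 percentage points under the ceiling. Now take the neighbouring flask charged with 17 mM of solid reagent: its t_x is 4.93 h, still inside 5.0 h, and its ceiling is 85.0%. At 5.00 h that flask shows solid reagent at 0%, quenched reagent at 1.87 mM, partner at 1.10 mM and c at 70.2%.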